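**Plan**

1. Locants used here: ring A is the cyclohexadienone (C1 ring carbonyl, C2 acetyl-bearing carbon, C3 and C5 enol carbons, C4 quaternary carbon, C6 carbon carrying the CH2 bridge); ring B is the phloroglucinol. Retrosynthetic cuts, in order: the CH2–ring B bond of the bridge, the C1–C2 bond of ring A, the C5–C6 bond, the C4–geranyl bond.
2. Forward: 4-hydroxy-3,6-dimethyl-2-pyranone already holds C2, C3, C4 (with its methyl), C5 and the acetyl carbons in a temporary lactone ring. Geranylation makes C4 quaternary, tert-butyl acetate enolate opens the lactone and adds C6 and C1, and thermolysis closes ring A at C1–C2. Ring B is made in two steps from phloroglucinol and joined last through a Mannich base.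
3. Enabling feature: in ring A, C2 is the central carbon of the β-diketone C3(=O)–C2–C(=O)CH3 and C1 is the carboxyl carbon of the β-keto acid unit C5(=O)–C6–C1. C1 can therefore be raised to an α-oxoketene with the enol carbon C2 placed 1,6 to it, and C4, which has no hydrogen, shuts the pyranone and aromatization channels.
4. Stereochemistry: the only stereocenter, C4, is set in step 1 by a chiral palladium catalyst (face selection on the planar pyranolate). No later step makes or breaks a bond at C4. The E olefin of the geranyl group comes from geranyl acetate.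

Key step: step 3

Assumption: the target is treated as the enol tautomer drawn, for which C4 is (R); CIP labels of the intermediates change with the neighbouring groups while the spatial arrangement stays the same. The ligand enantiomer of step 1 is assumed to be the one that gives (S)-3.

**Route**

Step 1
Reactants: 1 4-hydroxy-3,6-dimethyl-2H-pyran-2-one; 2 geranyl acetate [(2E)-3,7-dimethylocta-2,6-dien-1-yl acetate]
Product: 3 (3S)-3-[(2E)-3,7-dimethylocta-2,6-dien-1-yl]-3,6-dimethyl-2H-pyran-2,4(3H)-dione
Conditions: Pd2(dba)3·CHCl3 (2.5 mol%), DACH-phenyl bisphosphine ligand {N,N'-(trans-cyclohexane-1,2-diyl)bis[2-(diphenylphosphino)benzamide]} (7.5 mol%, enantiomer chosen for the S dione), Et3N (1.1 equiv), CH2Cl2, 0 °C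
Reagents that add atoms: none
Why: Proposed new method: the triethylammonium pyranolate of 1 is a soft, planar, prochiral carbon nucleophile that should attack the unsubstituted CH2 terminus of the cationic geranyl π-allyl palladium complex (formed from 2 and zerovalent palladium) on the face left open by the chiral ligand pocket, which sets C4, while any O-allyl ether re-ionizes to the same complex so that the C-quaternary dione accumulates; the closest known reaction types are the palladium-catalysed C3-allylation of 4-hydroxy-6-methyl-2-pyranone and the Tsuji–Trost asymmetric allylic alkylation of cyclic prochiral enolates with prenyl and geranyl electrophiles.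

Step 2
Reactants: 3 (3S)-3-[(2E)-3,7-dimethylocta-2,6-dien-1-yl]-3,6-dimethyl-2H-pyran-2,4(3H)-dione; 4 tert-butyl acetate
Product: 5 tert-butyl (4S)-4-[(2E)-3,7-dimethylocta-2,6-dien-1-yl]-4-methyl-3,5,7-trioxooctanoate
Conditions: 4 (2.5 equiv), LiN(i-Pr)2 (2.5 equiv), THF, −78 °C; then 3, −78 → −40 °C; AcOH quench at −78 °C
Reagents that add atoms: none
Why: The lactone carbonyl of 3 is a vinylogous mixed anhydride whose leaving group is a β-diketone enolate, so the ester enolate should add there and open the ring irreversibly (crossed Claisen acylation), the second equivalent of enolate holding the product as its dianion, and the quaternary stereocenter, which has no α-hydrogen, is untouched.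

Step 3
Reactants: 5 tert-butyl (4S)-4-[(2E)-3,7-dimethylocta-2,6-dien-1-yl]-4-methyl-3,5,7-trioxooctanoate
Product: 7 (4R)-2-acetyl-4-[(2E)-3,7-dimethylocta-2,6-dien-1-yl]-3,5-dihydroxy-4-methylcyclohexa-2,5-dien-1-one (monomer A), via acylketene 6 (not isolated)
Conditions: PhMe (0.01 M), 110 °C, t-BuOH removed by distillation, N2
Reagents that add atoms: none
Why: Proposed new method: on heating, the enol form of the tert-butyl β-keto ester should lose t-BuOH through a six-membered transition state to give the α-oxoketene 6, whose ketene carbon C1 is then attacked by the enol carbon C2 of the β-diketone arm, and tautomerization gives the enolized 2-acyl-1,3,5-trione 7. The closest known reaction types are the thermal acylketene transfer from tert-butyl acetoacetates to O-, N- and C-nucleophiles and the Claisen cyclization of 3,5,7-triketo esters to acylphloroglucinols. Ring A closes in a 6-exo-dig mode at the sp carbon of the ketene (the cumulated C=C stays in the ring), through either enol tautomer of the diketone. No new stereocenter is formed, and C4 cannot epimerize because it carries no hydrogen and the neutral conditions exclude retro-Claisen cleavage. The step needs C- over O-acylation and acylation over aldol closure: quaternary C4 blocks the dienylketene 6π-electrocyclization that normally leads to 2-pyranones, the ketene carbon is far more electrophilic than any ketone, and an O-acyl enol lactone, being an enol ester of a β-keto acid, should return to 6 at this temperature whereas the C-acyl product, a hydrogen-bonded vinylogous acid, cannot. High dilution and removal of t-BuOH suppress ketene dimerization and the back reaction.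

Step 4
Reactants: 8 phloroglucinol (benzene-1,3,5-triol); 9 butanoyl chloride
Product: 10 1-(2,4,6-trihydroxyphenyl)butan-1-one
Conditions: AlCl3 (3.5 equiv), PhNO2–CH2Cl2, 0 → 50 °C; then ice/aq. HCl
Reagents that add atoms: none
Why: Friedel–Crafts acylation of the very electron-rich arene should stop at the monoketone because the aryl ketone, held as its aluminium chelate, deactivates the ring.

Step 5
Reactants: 10 1-(2,4,6-trihydroxyphenyl)butan-1-one; 11 prenyl bromide (1-bromo-3-methylbut-2-ene)
Product: 12 1-[2,4,6-trihydroxy-3-(3-methylbut-2-en-1-yl)phenyl]butan-1-one (monomer B)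
Conditions: KOH (10% aq.), 11 (1.0 equiv), 0 °C → rt; then dilute HCl
Reagents that add atoms: none
Why: The phenoxide of an acylphloroglucinol is C-alkylated by the soft allylic bromide in water (C-prenylation), one equivalent of bromide limiting dialkylation, and the two free ring positions of 10 are equivalent, so only one mono-C-prenyl isomer can form.

Step 6
Reactants: 7 (4R)-2-acetyl-4-[(2E)-3,7-dimethylocta-2,6-dien-1-yl]-3,5-dihydroxy-4-methylcyclohexa-2,5-dien-1-one
Product: 13 (4R)-2-acetyl-6-[(dimethylamino)methyl]-4-[(2E)-3,7-dimethylocta-2,6-dien-1-yl]-3,5-dihydroxy-4-methylcyclohexa-2,5-dien-1-one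
Conditions: CH2(NMe2)2 (1.5 equiv), CH2Cl2, 0 °C → rt; evaporation
Reagents that add atoms: N,N,N',N'-tetramethylmethanediamine, CN(C)CN(C)C
Why: The acidic triketone protonates the aminal to a methyleneiminium ion that is captured by the only free enolic ring carbon C6 (Mannich reaction), and the excess amine keeps the zwitterionic Mannich base from eliminating and dimerizing.

Step 7
Reactants: 13 (4R)-2-acetyl-6-[(dimethylamino)methyl]-4-[(2E)-3,7-dimethylocta-2,6-dien-1-yl]-3,5-dihydroxy-4-methylcyclohexa-2,5-dien-1-one; 12 1-[2,4,6-trihydroxy-3-(3-methylbut-2-en-1-yl)phenyl]butan-1-one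
Product: 15 (4R)-2-acetyl-6-{[3-butanoyl-2,4,6-trihydroxy-5-(3-methylbut-2-en-1-yl)phenyl]methyl}-4-[(2E)-3,7-dimethylocta-2,6-dien-1-yl]-3,5-dihydroxy-4-methylcyclohexa-2,5-dien-1-one (target), via methylidene trione 14 (not isolated)
Conditions: 12 (1.5 equiv), MeCN, 65 °C, N2 sweep
Reagents that add atoms: none
Why: Loss of dimethylamine from the Mannich base unmasks the 6-methylidene trione 14, a quinone-methide-like acceptor that should alkylate the only free ring carbon of 12 (Michael/Friedel–Crafts alkylation, the usual way to methylene-bridged acylphloroglucinol dimers), so the unsymmetrical bridge forms in a directed way and not statistically.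

**Compound list**

1 | 4-hydroxy-3,6-dimethyl-2H-pyran-2-one | CC1=CC(O)=C(C)C(=O)O1 | starting material
2 | geranyl acetate, (2E)-3,7-dimethylocta-2,6-dien-1-yl acetate | CC(=O)OC/C=C(\C)CCC=C(C)C | starting material
3 | (3S)-3-[(2E)-3,7-dimethylocta-2,6-dien-1-yl]-3,6-dimethyl-2H-pyran-2,4(3H)-dione | CC1=CC(=O)[C@](C)(C/C=C(\C)CCC=C(C)C)C(=O)O1 | intermediate
4 | tert-butyl acetate | CC(=O)OC(C)(C)C | starting material
5 | tert-butyl (4S)-4-[(2E)-3,7-dimethylocta-2,6-dien-1-yl]-4-methyl-3,5,7-trioxooctanoate | CC(C)(C)OC(=O)CC(=O)[C@@](C)(C/C=C(\C)CCC=C(C)C)C(=O)CC(C)=O | intermediate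
6 | (4S)-4-[(2E)-3,7-dimethylocta-2,6-dien-1-yl]-4-methyloct-1-ene-1,3,5,7-tetrone (acylketene) | O=C=CC(=O)[C@@](C)(C/C=C(\C)CCC=C(C)C)C(=O)CC(C)=O | intermediate
7 | (4R)-2-acetyl-4-[(2E)-3,7-dimethylocta-2,6-dien-1-yl]-3,5-dihydroxy-4-methylcyclohexa-2,5-dien-1-one (monomer A) | O=C1C=C(O)[C@@](C)(C/C=C(\C)CCC=C(C)C)C(O)=C1C(C)=O | intermediate
8 | phloroglucinol, benzene-1,3,5-triol | Oc1cc(O)cc(O)c1 | starting material
9 | butanoyl chloride | CCCC(Cl)=O | starting material
10 | 1-(2,4,6-trihydroxyphenyl)butan-1-one | CCCC(=O)c1c(O)cc(O)cc1O | intermediate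
11 | prenyl bromide, 1-bromo-3-methylbut-2-ene | CC(C)=CCBr | starting material
12 | 1-[2,4,6-trihydroxy-3-(3-methylbut-2-en-1-yl)phenyl]butan-1-one (monomer B) | CCCC(=O)c1c(O)cc(O)c(CC=C(C)C)c1O | intermediate
13 | (4R)-2-acetyl-6-[(dimethylamino)methyl]-4-[(2E)-3,7-dimethylocta-2,6-dien-1-yl]-3,5-dihydroxy-4-methylcyclohexa-2,5-dien-1-one | CN(C)CC1=C(O)[C@@](C)(C/C=C(\C)CCC=C(C)C)C(O)=C(C(C)=O)C1=O | intermediate
14 | (4S)-2-acetyl-4-[(2E)-3,7-dimethylocta-2,6-dien-1-yl]-3-hydroxy-4-methyl-6-methylidenecyclohex-2-ene-1,5-dione | C=C1C(=O)[C@@](C)(C/C=C(\C)CCC=C(C)C)C(O)=C(C(C)=O)C1=O | intermediate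
15 | (4R)-2-acetyl-6-{[3-butanoyl-2,4,6-trihydroxy-5-(3-methylbut-2-en-1-yl)phenyl]methyl}-4-[(2E)-3,7-dimethylocta-2,6-dien-1-yl]-3,5-dihydroxy-4-methylcyclohexa-2,5-dien-1-one | CCCC(=O)c1c(O)c(CC=C(C)C)c(O)c(CC2=C(O)[C@@](C)(C/C=C(\C)CCC=C(C)C)C(O)=C(C(C)=O)C2=O)c1O | target

**Count and risks**

Total steps: 7. Longest linear sequence: 5 (steps 1, 2, 3, 6, 7).

Steps most likely to fail:

Step 1 (Proposed new method). Facial selectivity on the pyranolate may be poor, the enantiomeric purity may erode through re-ionization of the C–allyl bond of the product, or O-allylation may persist. The fallback uses known chemistry and replaces asymmetric catalysis by resolution. Setting out from 1 and 2, the allylation is run with the achiral catalyst Pd(PPh3)4 (Et3N, THF, rt), which should give racemic 3-[(2E)-3,7-dimethylocta-2,6-dien-1-yl]-3,6-dimethyl-2H-pyran-2,4(3H)-dione F1. Preparative chromatography on a chiral stationary phase (supercritical CO2/MeOH) should separate it into 3 and the enantiomer (3R)-3-[(2E)-3,7-dimethylocta-2,6-dien-1-yl]-3,6-dimethyl-2H-pyran-2,4(3H)-dione F2, which is discarded. The route is rejoined at 3.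

Step 3 (Proposed new method). The ketene may be captured at oxygen to give an enol lactone that does not revert, or it may oligomerize. The fallback is the known base-mediated Claisen cyclization of a 3,5,7-triketo ester. Setting out from 3, methyl acetate and LiN(i-Pr)2 (THF, −78 °C) in place of 4 should give methyl (4S)-4-[(2E)-3,7-dimethylocta-2,6-dien-1-yl]-4-methyl-3,5,7-trioxooctanoate F3. This is cyclized with Mg(OMe)2 in MeOH at reflux, where magnesium chelation of both β-dicarbonyl units favours C-acylation, and acidified. The route is rejoined at 7.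

Step 2. The basic enolate may deprotonate the 6-methyl group of 3, or add at the enone carbon or the ketone instead of the lactone carbonyl. The fallback is a non-basic acyl transfer. Setting out from 3, Meldrum's acid and DMAP (CH2Cl2, 0 °C → rt) should open the lactone through an acylpyridinium ion and give the acyl Meldrum's acid 5-[(2R)-2-[(2E)-3,7-dimethylocta-2,6-dien-1-yl]-1-hydroxy-2-methyl-3,5-dioxohexylidene]-2,2-dimethyl-1,3-dioxane-4,6-dione F4. Heating F4 with t-BuOH in PhMe at 80 °C should then give the tert-butyl β-keto ester with loss of acetone and CO2. The route is rejoined at 5.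

**Further compounds**

F1 | step 1 | racemic 3-[(2E)-3,7-dimethylocta-2,6-dien-1-yl]-3,6-dimethyl-2H-pyran-2,4(3H)-dione | CC1=CC(=O)C(C)(C/C=C(\C)CCC=C(C)C)C(=O)O1
F2 | step 1 | (3R)-3-[(2E)-3,7-dimethylocta-2,6-dien-1-yl]-3,6-dimethyl-2H-pyran-2,4(3H)-dione | CC1=CC(=O)[C@@](C)(C/C=C(\C)CCC=C(C)C)C(=O)O1
F3 | step 3 | methyl (4S)-4-[(2E)-3,7-dimethylocta-2,6-dien-1-yl]-4-methyl-3,5,7-trioxooctanoate | COC(=O)CC(=O)[C@@](C)(C/C=C(\C)CCC=C(C)C)C(=O)CC(C)=O
F4 | step 2 | 5-[(2R)-2-[(2E)-3,7-dimethylocta-2,6-dien-1-yl]-1-hydroxy-2-methyl-3,5-dioxohexylidene]-2,2-dimethyl-1,3-dioxane-4,6-dione | CC(=O)CC(=O)[C@](C)(C/C=C(\C)CCC=C(C)C)C(O)=C1C(=O)OC(C)(C)OC1=O
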